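Every exchange spends one incoming ligand and frees one leaving ligand, so their sum stays at 2.20 of the charge.

    complex with two exchanged + incoming ligand ⇌ leaving ligand + complex with three exchanged (K1 = 24.7, k1 = 0.771 L mol⁻¹ s⁻¹)
    starting complex + incoming ligand ⇌ leaving ligand + complex with one exchanged (K2 = 1.4, k2 = 0.125 L mol⁻¹ s⁻¹)
    starting complex + complex with one exchanged → side product (k3 = 0.00800 L mol⁻¹ s⁻¹)
    complex with one exchanged + capture agent → trapped intermediate (k4 = 0.189 L mol⁻¹ s⁻¹)
    complex with one exchanged + incoming ligand ⇌ leaving ligand + complex with two exchanged (K5 = 0.80, k5 = 0.335 L mol⁻¹ s⁻¹)
    complex with two exchanged ⇌ isomer of the product (K6 = 0.906, k6 = 1.18 × 10⁻⁴ s⁻¹)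

the same everywhere: starting complex 0.011 M; incoming ligand 1.20 equiv; leaving ligand 1.00 equiv; time 1.5 h

| charge | capture agent |
|---|---|
| birch | 0.120 mM |
| elm | 0.400 mM |
| cedar | 1.20 mM |
| larch | 3.00 mM |
| ash | 10.0 mM |

- percentages count the starting complex that a species holds: one side product counts as two
- "hardly changes" means that all values lie within two and a half points (for a concentration: within two and a half percent of the largest)
- run time (birch): 1.5 h

- share of complex with two exchanged in all that became complex with two exchanged or complex with three exchanged or trapped intermediate or side product or isomer of the product for birch, elm, cedar, larch, ash, in this order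
- how that number moves from the first to the last of them (falls, then rises / hardly changes / falls all the way / rises all the way / rises, then falls)

**First way.** We count in fractions of the starting complex charged. By its forward rate alone, step 2 halves the starting complex in 0.12 h, shorter than the run. Step 3 halves the complex with one exchanged in 2.2 h, slower. So we hold each exchange at equilibrium, a pre-equilibrium, and treat the drains as slow. Suppose 0.800 of incoming ligand is spent. The ligand balance leaves 0.400 incoming and 1.80 leaving ligand, a ratio of 0.222. We call this the ligand ratio, free incoming over free leaving ligand. Each rung of the exchange ladder stands above the one below by its constant times this ratio.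

**Second way.** The ladder counts exchanges independently of the balance. Its weights sum to 1.67, and the weighted mean gives 0.798 exchanges per complex. This meets the supposed figure, so we trust the ratio.

**Birch reckoned.** The ladder puts 0.0331 in the complex with two exchanged and 0.182 in the complex with three exchanged. The slow steps, run at ladder levels, add 0.106 of side product, 0.0152 of isomer and 0.00956 of trapped intermediate. Our share for birch is 9.58%.

**Ash reckoned.** The same sum gives 0.797 trapped and a share of 2.92%, lower than in birch. But ladder and drains together hold 1.92 of the charge in ash, more than exists, against 1.13 in birch. This way cheats, so we keep the direction of the ash figure and not its size, and we commit to a steady fall.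

**The result.** The forecast gave 9.5%, 8.8%, 7.2%, 5% and 2%, a row that falls all the way, on the ground that added capture agent “shrinks the two-exchanged complex and inflates the denominator”. The simulation gives 9.30%, 8.69%, 7.20%, 4.89% and 1.45%, and the row falls all the way.

**Why it falls.** In birch the end state gives a ligand ratio of 0.223 against our 0.222, and the top rung stands at 5.65 against 5.49 reckoned. In ash the ratio reads 0.188, so the rung should be 4.64, yet it stands at 6.27. The way back from the complex with three exchanged to the complex with two exchanged is the largest single effect on the fall from birch to ash, but not the main reason. Without it, the change from birch to ash shrinks from 7.8 percentage points to 1.1 points.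

(The rate constants are those of an exercise; the flask was simulated.)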